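The route disconnects both C8–CH2 bonds of the gem-diprenyl group. In the target, C8 is the quaternary carbon of the carbocyclic ring A (C4a–C8a), between the C7 ketone and the enol-ether carbon C8a. In the aromatic parent it is the only ring carbon still bearing hydrogen, flanked by the free 7-OH and the lactone oxygen O1. An aromatic prenyltransferase should transfer two dimethylallyl groups from the diphosphate to this carbon and dearomatise ring A in one operation, closing no ring and creating no stereocentre. Its substrate is the complete (4S)-5,7-dihydroxy-6-[(2R)-2-methylbutanoyl]-4-phenylchroman-2-one, built so that the lactone oxygen lies para to the acyl group by construction.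

Key step: step 8

Remark on the chemistry: the target SMILES encodes (2R) at the side chain and (4S) at C4. A free 2-acylphloroglucinol could lactonise on either oxygen beside a new C–C bond, so the two oxygens flanking the acyl group stay methylated until the lactone exists; this also keeps acidic, chelating phenols away from the rhodium catalyst.
Assumption: recombinant AtaPT (the aromatic prenyltransferase of Aspergillus terreus) is available by standard expression in E. coli, and the diphosphate is handled as its tris-ammonium salt.

Step 1
Reactants: 1 3,5-dimethoxyphenol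
Product: 2 (3,5-dimethoxyphenoxy)tri(propan-2-yl)silane
Conditions: i-Pr3SiCl, imidazole, DMF, rt
Reagents that add atoms: chlorotri(propan-2-yl)silane, CC(C)[Si](Cl)(C(C)C)C(C)C
Why: Silyl ether formation at the only hydroxyl group gives a bulky, weakly coordinating silyloxy group that should survive n-BuLi and not direct the metalation of step 3.

Step 2
Reactants: 3 (2R)-2-methylbutanoic acid
Product: 5 (2R)-N-methoxy-N,2-dimethylbutanamide, via acyl imidazolide 4 (not isolated)
Conditions: 1,1'-carbonyldiimidazole, CH2Cl2, 0 °C to rt; then MeNH(OMe)·HCl, rt
Reagents that add atoms: N,O-dimethylhydroxylamine hydrochloride, CNOC.Cl (1,1'-carbonyldiimidazole, O=C(n1ccnc1)n1ccnc1, supplies only the imidazole of 4)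
Why: Weinreb amide formation through the acyl imidazolide involves no ketene or other planar species at C2, so the (R) centre of 3 should be carried over unchanged.

Step 3
Reactants: 2 (3,5-dimethoxyphenoxy)tri(propan-2-yl)silane; 5 (2R)-N-methoxy-N,2-dimethylbutanamide
Product: 8 (2R)-1-(4-hydroxy-2,6-dimethoxyphenyl)-2-methylbutan-1-one, via aryllithium 6 (not isolated), via silyl ketone 7 (not isolated)
Conditions: n-BuLi, THF, 0 °C to rt; 5, −78 to 0 °C; AcOH, then n-Bu4NF, 0 °C to rt
Reagents that add atoms: none
Why: Directed ortho-metalation, Weinreb ketone synthesis and buffered fluoride desilylation run in sequence, in which the two methoxy groups cooperate to lithiate the carbon between them (para to the silyloxy group), the N,O-chelated adduct releases the ketone only on protonation so the α-centre never meets the aryllithium as a ketone, and the single phenol freed is the future lactone oxygen.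

Step 4
Reactants: 8 (2R)-1-(4-hydroxy-2,6-dimethoxyphenyl)-2-methylbutan-1-one; 9 ethyl prop-2-ynoate
Product: 11 5,7-dimethoxy-6-[(2R)-2-methylbutanoyl]-2H-chromen-2-one, via cinnamate 10 (not isolated)
Conditions: Pd(OAc)2 (5 mol %), CF3CO2H/CH2Cl2, 0 °C to rt
Reagents that add atoms: none
Why: Fujiwara-type trans-hydroarylation of the propiolate (a mild relative of the Pechmann coumarin synthesis) attacks one of the two equivalent carbons ortho to the hydroxyl group, and the (Z)-cinnamate 10 can lactonise only onto that hydroxyl group, which fixes the 6-acyl pattern without a regiochemical choice.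

Step 5
Reactants: 11 5,7-dimethoxy-6-[(2R)-2-methylbutanoyl]-2H-chromen-2-one
Product: 12 (4S)-5,7-dimethoxy-6-[(2R)-2-methylbutanoyl]-4-phenyl-3,4-dihydro-2H-chromen-2-one
Conditions: PhB(OH)2 (excess, in portions), Rh(acac)(C2H4)2 (3 mol %), (S)-SEGPHOS, 1,4-dioxane/H2O (10:1), 60 °C
Reagents that add atoms: phenylboronic acid, OB(O)c1ccccc1
Why: In this Hayashi–Miyaura asymmetric conjugate addition the phenylrhodium species inserts the C3=C4 bond and the oxa-π-allyl intermediate is hydrolysed, with C4 set by the chiral bisphosphine independently of the remote side-chain centre, and since the (R)-ligand is known to give (R)-4-arylchroman-2-ones from simple coumarins and the priority order at C4 is unchanged here, (S)-SEGPHOS should give 4S.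

Step 6
Reactants: 12 (4S)-5,7-dimethoxy-6-[(2R)-2-methylbutanoyl]-4-phenyl-3,4-dihydro-2H-chromen-2-one
Product: 13 (4S)-5,7-dihydroxy-6-[(2R)-2-methylbutanoyl]-4-phenyl-3,4-dihydro-2H-chromen-2-one
Conditions: BBr3, CH2Cl2, −78 to 0 °C; ice water
Reagents that add atoms: none
Why: Lewis-acid cleavage of aryl methyl ethers by BBr3 should remove both methoxy groups, which flank the ketone, while the aryl lactone offers bromide no alkyl–oxygen bond and the cold aqueous, alcohol-free quench avoids a lactone opening that could reclose on the 5-oxygen instead of O1.

Step 7
Reactants: 14 1-bromo-3-methylbut-2-ene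
Product: 15 tris-ammonium dimethylallyl diphosphate
Conditions: (n-Bu4N)3HP2O7, MeCN, rt; Dowex 50WX8 (NH4+ form), aq. NH4HCO3; cellulose chromatography
Reagents that add atoms: tris(tetrabutylammonium) hydrogen diphosphate, CCCC[N+](CCCC)(CCCC)CCCC.CCCC[N+](CCCC)(CCCC)CCCC.CCCC[N+](CCCC)(CCCC)CCCC.OP(=O)([O-])OP(=O)([O-])[O-]; ammonium hydrogencarbonate, [NH4+].OC([O-])=O
Why: Davisson–Poulter diphosphorylation is an SN2 displacement of the primary allylic bromide by the diphosphate anion, followed by cation exchange to the ammonium form that enzymes tolerate.

Step 8
Reactants: 13 (4S)-5,7-dihydroxy-6-[(2R)-2-methylbutanoyl]-4-phenyl-3,4-dihydro-2H-chromen-2-one; 15 tris-ammonium dimethylallyl diphosphate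
Product: 17 (4S)-5-hydroxy-8,8-bis(3-methylbut-2-en-1-yl)-6-[(2R)-2-methylbutanoyl]-4-phenyl-3,4-dihydro-2H-chromene-2,7(8H)-dione (target CNP0311143.1), via monoprenyl phenol 16 (not isolated)
Conditions: recombinant AtaPT, 15 (3 equiv), Tris-HCl buffer (50 mM, pH 7.5), CaCl2 (5 mM), DMSO (5 % v/v), 30 °C; then pH 4, EtOAc extraction, chromatography
Reagents that add atoms: none
Why: Proposed new method: ionisation of 15 in the active site gives a dimethylallyl cation, and C8 of 13 (ortho to the free 7-OH, para to the 5-OH, the only ring carbon bearing hydrogen) attacks its primary carbon; loss of H-8 gives 16, and a second transfer to the same carbon can end only by loss of the 7-OH proton, leaving the C7 ketone, the chelated C5 enol and the quaternary C8. The closest known reaction is the gem-diprenylation of simple acylphloroglucinols by prenyltransferases of the dimethylallyltryptophan synthase family, together with the third prenyl transfer of hop bitter-acid biosynthesis; acceptance of a substrate whose third phenol oxygen is tied up in a lactone is the untested element. No ring is closed and no stereocentre is formed, because C8 carries two identical groups, and C4 and the side-chain centre are not touched near neutral pH. The step needs C- over O-alkylation, normal over reverse attachment and exactly two transfers to one carbon: the first two rest on the enzyme pocket, the third on the substrate, since C6 and C4a are blocked and the dienone product is no longer a phenol nucleophile. The lactone of 13 and the vinylogous-anhydride-like lactone of 17 are the base-sensitive points, so the incubation is kept short and ended by acidification before extraction.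

Compound list
1 | 3,5-dimethoxyphenol | COc1cc(O)cc(OC)c1 | starting material
2 | (3,5-dimethoxyphenoxy)tri(propan-2-yl)silane | COc1cc(OC)cc(O[Si](C(C)C)(C(C)C)C(C)C)c1 | intermediate
3 | (2R)-2-methylbutanoic acid | CC[C@@H](C)C(O)=O | starting material
4 | 1-[(2R)-2-methylbutanoyl]-1H-imidazole (acyl imidazolide, not isolated) | CC[C@@H](C)C(=O)n1ccnc1 | intermediate
5 | (2R)-N-methoxy-N,2-dimethylbutanamide | CC[C@@H](C)C(=O)N(C)OC | intermediate
6 | {2,6-dimethoxy-4-[tri(propan-2-yl)silyloxy]phenyl}lithium (aryllithium, not isolated) | [Li]c1c(OC)cc(O[Si](C(C)C)(C(C)C)C(C)C)cc1OC | intermediate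
7 | (2R)-1-{2,6-dimethoxy-4-[tri(propan-2-yl)silyloxy]phenyl}-2-methylbutan-1-one (silyl ketone, not isolated) | CC[C@@H](C)C(=O)c1c(OC)cc(O[Si](C(C)C)(C(C)C)C(C)C)cc1OC | intermediate
8 | (2R)-1-(4-hydroxy-2,6-dimethoxyphenyl)-2-methylbutan-1-one | CC[C@@H](C)C(=O)c1c(OC)cc(O)cc1OC | intermediate
9 | ethyl prop-2-ynoate (ethyl propiolate) | CCOC(=O)C#C | starting material
10 | ethyl (2Z)-3-{6-hydroxy-2,4-dimethoxy-3-[(2R)-2-methylbutanoyl]phenyl}prop-2-enoate (cinnamate, not isolated) | CC[C@@H](C)C(=O)c1c(OC)cc(O)c(/C=C\C(=O)OCC)c1OC | intermediate
11 | 5,7-dimethoxy-6-[(2R)-2-methylbutanoyl]-2H-chromen-2-one | CC[C@@H](C)C(=O)c1c(OC)cc2OC(=O)C=Cc2c1OC | intermediate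
12 | (4S)-5,7-dimethoxy-6-[(2R)-2-methylbutanoyl]-4-phenyl-3,4-dihydro-2H-chromen-2-one | CC[C@@H](C)C(=O)c1c(OC)c2c(OC(=O)C[C@H]2c2ccccc2)cc1OC | intermediate
13 | (4S)-5,7-dihydroxy-6-[(2R)-2-methylbutanoyl]-4-phenyl-3,4-dihydro-2H-chromen-2-one (substrate of the key step) | CC[C@@H](C)C(=O)c1c(O)c2c(OC(=O)C[C@H]2c2ccccc2)cc1O | intermediate
14 | 1-bromo-3-methylbut-2-ene (prenyl bromide) | CC(C)=CCBr | starting material
15 | tris-ammonium dimethylallyl diphosphate | CC(C)=CCOP(=O)([O-])OP(=O)([O-])[O-].[NH4+].[NH4+].[NH4+] | intermediate
16 | (4S)-5,7-dihydroxy-8-(3-methylbut-2-en-1-yl)-6-[(2R)-2-methylbutanoyl]-4-phenyl-3,4-dihydro-2H-chromen-2-one (monoprenyl phenol, not isolated) | CC[C@@H](C)C(=O)c1c(O)c2c(OC(=O)C[C@H]2c2ccccc2)c(CC=C(C)C)c1O | intermediate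
17 | (4S)-5-hydroxy-8,8-bis(3-methylbut-2-en-1-yl)-6-[(2R)-2-methylbutanoyl]-4-phenyl-3,4-dihydro-2H-chromene-2,7(8H)-dione (CNP0311143.1) | CC[C@@H](C)C(=O)C1=C(O)C2=C(OC(=O)C[C@H]2c2ccccc2)C(CC=C(C)C)(CC=C(C)C)C1=O | target

Total step count: 8. Longest linear sequence: 6 steps (1, 3, 4, 5, 6, 8); steps 2 and 7 supply the side branches.

Steps most likely to fail

Step 8 (the step labelled as a proposed new method). The enzyme may not bind the lactone-bearing substrate productively, turnover may stop after the first transfer, the cation may be captured by oxygen or through its tertiary carbon, or either lactone may open during the incubation. The fallback sets out from 13 and uses the classical base-mediated dearomatising C-prenylation of acylphloroglucinols (the lupulone-type alkylation), run without hydroxide or alkoxide so that the lactone stays closed. Sodium hydride (one equivalent per phenol, no excess) in toluene/THF at 0 °C with slow addition of 14 should give the C8-alkylated phenol 16, which is isolated. A second round of sodium hydride and 14 should then alkylate the same carbon and give the dienone. O-prenyl ethers are the expected by-products and are removed by chromatography. The fallback makes no compound outside the list (F0) and comes back to the route at 17.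

Step 5. Carbometalation at a β-carbon next to the peri 5-methoxy group may be slow, so that protodeboronation of the boronic acid outruns addition, and the higher temperature then needed may erode facial selectivity. The fallback sets out from 8 and forms the C4–C4a bond instead of the C4–phenyl bond, by the organocatalytic enantioselective Friedel–Crafts alkylation and hemiacetalisation of electron-rich phenols with enals. Treating 8 with (E)-cinnamaldehyde, (S)-α,α-diphenylprolinol trimethylsilyl ether and benzoic acid in toluene should give the lactol (2R)-1-[(4S)-2-hydroxy-5,7-dimethoxy-4-phenyl-3,4-dihydro-2H-chromen-6-yl]-2-methylbutan-1-one F1. The (S)-catalyst is chosen by the usual face-shielding model of the iminium ion, which places the aryl group to give 4S. Only one hydroxyl group is present, so the ring can close in one way only. Oxidation of F1 with Dess–Martin periodinane in CH2Cl2 should give the lactone, and the fallback comes back to the route at 12, bypassing 11.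

Step 4. Electrophilic attack on a ring deactivated by the para acyl group may be sluggish, with oligomerisation of the propiolate or acid-promoted loss of the acyl group competing. The fallback sets out from 8 and reverses the order of bond formation. Esterification with propiolic acid and N,N'-dicyclohexylcarbodiimide in CH2Cl2 at 0 °C should give 3,5-dimethoxy-4-[(2R)-2-methylbutanoyl]phenyl prop-2-ynoate F2. Its intramolecular 6-endo hydroarylation with a monovalent gold catalyst (Ph3PAuCl/AgOTf, CH2Cl2, rt), a known cycloisomerisation of aryl alkynoates to coumarins, should then close the ring at the carbon ortho to the ester oxygen. The fallback comes back to the route at 11.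

Further compounds
F0 | step 8 | none | none
F1 | step 5 | (2R)-1-[(4S)-2-hydroxy-5,7-dimethoxy-4-phenyl-3,4-dihydro-2H-chromen-6-yl]-2-methylbutan-1-one (lactol, both C2 epimers) | CC[C@@H](C)C(=O)c1c(OC)c2c(OC(O)C[C@H]2c2ccccc2)cc1OC
F2 | step 4 | 3,5-dimethoxy-4-[(2R)-2-methylbutanoyl]phenyl prop-2-ynoate | CC[C@@H](C)C(=O)c1c(OC)cc(OC(=O)C#C)cc1OC
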